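Numbering as for lignans: ring A holds O1, C7', C8', C8 and C9; ring B holds O2, C7, C8, C8' and C9'. Enabling feature: the tertiary OH on C8 and the ring A oxygen O1 on C7' are separated only by C8', and seen from ring B the OH and the C8'–C7' bond lie on opposite faces. Joining C7' to C8 on paper therefore gives a C7'–C8–C8' cyclopropane fused to ring B, and opening it oxidatively with inversion at C8 returns exactly this array.
Retrosynthesis: the two phenol protecting groups come off last. Next C8–OH and C7'–O1 are cut and C7'–C8 is redrawn (arylcyclopropyl carbinol), then C7'–C8 and C7'–C8' (aryl carbenoid plus dihydrofuran), then C8=C8' (metathesis), O2–C9' (allylation) and C7–C8 (Ni/Cr coupling). This leads back to two differently protected syringaldehydes.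
Forward order: C7–C8 bond, ring B by ring-closing metathesis, cyclopropane, ring A by anodic opening of the cyclopropane, then the two deprotections.
Stereochemistry: C7 comes from a chiral ligand on chromium. The C7 aryl group sends the carbenoid to the opposite face of ring B, which fixes C8' and the cyclopropane face. Water inverts C8, and the cis-fused bicycle turns the C7' aryl group to the convex face.

Key step: step 10

Assumption: the (S)-configured ligand of step 3 is taken to give the (R)-carbinol. The sense is to be confirmed by Mosher ester analysis, and the enantiomeric ligand would be used otherwise.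

Step 1
Reactants: 1 syringaldehyde
Product: 2 4-formyl-2,6-dimethoxyphenyl pivalate
Conditions: PivCl (1.2 equiv), Et3N (1.5 equiv), DMAP (5 mol %), CH2Cl2, 0 °C to rt
Reagents that add atoms: pivaloyl chloride, CC(C)(C)C(=O)Cl
Why: DMAP-catalysed O-acylation of the phenol; the ester makes this ring the poorer electron donor for step 10, and its bulk between two ortho methoxy groups should carry it through steps 3 to 10.

Step 2
Reactants: 3 2-bromoprop-2-en-1-ol
Product: 4 [(2-bromoprop-2-en-1-yl)oxy](tert-butyl)diphenylsilane
Conditions: TBDPSCl (1.05 equiv), imidazole (2.2 equiv), CH2Cl2, 0 °C to rt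
Reagents that add atoms: tert-butyl(chloro)diphenylsilane, CC(C)(C)[Si](Cl)(c1ccccc1)c1ccccc1
Why: Imidazole-promoted O-silylation; the bulky silyl group is preferred to smaller ones because it resists O-to-O migration to the neighbouring alkoxide in step 4.

Step 3
Reactants: 2 4-formyl-2,6-dimethoxyphenyl pivalate; 4 [(2-bromoprop-2-en-1-yl)oxy](tert-butyl)diphenylsilane
Product: 5 4-[(1R)-2-{[(tert-butyldiphenylsilyl)oxy]methyl}-1-hydroxyprop-2-en-1-yl]-2,6-dimethoxyphenyl pivalate
Conditions: CrCl2 (3 equiv), (S)-N-[2-(4-isopropyl-4,5-dihydrooxazol-2-yl)-6-methylphenyl]methanesulfonamide (3.3 equiv), Et3N (3.3 equiv), NiCl2 (5 mol %), 4 (1.5 equiv), THF, rt; aqueous ethylenediamine work-up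
Reagents that add atoms: none
Why: Enantioselective Nozaki–Hiyama–Kishi coupling: zerovalent nickel formed in situ activates the 2-bromoalkene, the alkenyl group passes to trivalent chromium and adds only to the aldehyde (aryl ester and silyl ether are inert), and the oxazoline–sulfonamide on chromium differentiates the aldehyde faces, which sets C7 as R.

Step 4
Reactants: 5 the (R)-allylic alcohol; 6 allyl bromide
Product: 7 4-[(1R)-1-(allyloxy)-2-{[(tert-butyldiphenylsilyl)oxy]methyl}prop-2-en-1-yl]-2,6-dimethoxyphenyl pivalate
Conditions: NaH (1.2 equiv), 6 (2 equiv), n-Bu4NI (10 mol %), THF–DMF 4:1, 0 °C to rt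
Reagents that add atoms: none
Why: Williamson ether synthesis on the sodium alkoxide; the C7–O bond is not broken, so the configuration is kept, and the doubly ortho-flanked pivalate is too hindered for acyl transfer at this temperature.

Step 5
Reactants: 7 the allyl ether diene
Product: 8 4-[(2R)-3-{[(tert-butyldiphenylsilyl)oxy]methyl}-2,5-dihydrofuran-2-yl]-2,6-dimethoxyphenyl pivalate
Conditions: second-generation Grubbs catalyst (H2IMes)(PCy3)Cl2Ru=CHPh (3 mol %), 1,4-benzoquinone (10 mol %), CH2Cl2 (0.01 M), reflux
Reagents that add atoms: none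
Why: Ring-closing metathesis of a monosubstituted with a 1,1-disubstituted alkene closes ring B as a 2,5-dihydrofuran, driven by loss of ethene; C7 is not involved, and benzoquinone suppresses ruthenium hydride isomerisation to the enol ether.

Step 6
Reactants: 8 the silylated dihydrofuran
Product: 9 4-[(2R)-3-(hydroxymethyl)-2,5-dihydrofuran-2-yl]-2,6-dimethoxyphenyl pivalate
Conditions: n-Bu4NF (1.5 equiv), AcOH (1.5 equiv), THF, rt
Reagents that add atoms: none
Why: Fluoride-induced desilylation, buffered with acetic acid so that neither a free alkoxide nor basic fluoride can attack the aryl pivalate or the doubly activated C7–H.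

Step 7
Reactants: 1 syringaldehyde
Product: 10 4-(benzyloxy)-3,5-dimethoxybenzaldehyde
Conditions: BnBr (1.1 equiv), K2CO3 (1.5 equiv), DMF, 50 °C
Reagents that add atoms: benzyl bromide, BrCc1ccccc1
Why: Williamson etherification of the phenolate; the ether keeps this ring electron-rich, so that it is the one oxidised in step 10.

Step 8
Reactants: 10 4-(benzyloxy)-3,5-dimethoxybenzaldehyde; 11 p-toluenesulfonyl hydrazide
Product: 12 (E)-N'-[4-(benzyloxy)-3,5-dimethoxybenzylidene]-4-methylbenzenesulfonohydrazide
Conditions: 11 (1.05 equiv), MeOH, rt; the product should crystallise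
Reagents that add atoms: none
Why: Condensation of an aromatic aldehyde with a sulfonyl hydrazide to the tosylhydrazone, a storable precursor of the diazo compound.

Step 9
Reactants: 9 the dihydrofuran methanol; 12 the tosylhydrazone
Product: 15 4-[(1S,2R,5R,6S)-6-(4-benzyloxy-3,5-dimethoxyphenyl)-1-(hydroxymethyl)-3-oxabicyclo[3.1.0]hexan-2-yl]-2,6-dimethoxyphenyl pivalate, via aryldiazomethane 13 (not isolated), via iodozinc carbenoid 14 (not isolated)
Conditions: 12 (3 equiv), 14% aq NaOH, BnEt3NCl (10 mol %), toluene, 65 °C; the dried red toluene layer is added over 6 h to 9 and ZnI2 (20 mol %) in CH2Cl2, 0 °C to rt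
Reagents that add atoms: none
Why: Phase-transfer Bamford–Stevens fragmentation releases 13 (expected to be about as stable as phenyldiazomethane, since the two meta methoxy groups offset the twisted para alkoxy donor), ZnI2 turns it into the Simmons–Smith-type carbenoid 14, and this zinc-catalysed cyclopropanation of an allylic alcohol adds ArCH suprafacially to C8=C8' on the ring B face opposite the C7 aryl group, which sets C8 and C8'; C7' is drawn with its aryl group exo, and its configuration does not matter because step 10 erases it.

Step 10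
Reactants: 15 the arylcyclopropyl carbinol
Product: 17 (7R,7'S,8S,8'R)-8-hydroxysyringaresinol 4-pivalate 4'-benzyl ether, via ring-opened C7' cation 16 (not isolated)
Conditions: undivided cell, reticulated vitreous carbon anode, Pt cathode, LiClO4 (0.1 M), MeCN–H2O 9:1, 2,6-lutidine (1 equiv), argon, 0 °C, anode held at the first oxidation wave of 15 (located by cyclic voltammetry), about 2.1 F/mol
Reagents that add atoms: water, O
Why: Proposed new method: the anode takes one electron from the 4-benzyloxy-3,5-dimethoxyphenyl ring (the pivaloyloxy ring on C7 is the poorer donor and is not conjugated with the three-membered ring), and the resulting radical cation has loosened C7'–C8 and C7'–C8' bonds. Water displaces C7' from the fully substituted carbon C8 along the rear of the C7'–C8 bond (three-electron SN2), so C8 is inverted: its hydroxyl ends on the ring B face away from C7' and C9 moves to the C7' side, while C7 and C8' are untouched. The C7' benzylic radical is much easier to oxidise than 15 and gives cation 16, which the now cis C9 hydroxyl captures in a 5-exo-trig closure of ring A; because ring B holds C8 and C8', only the cis-fused bicycle can form. C7' is set in this closure, the planar cation turning its aryl group to the convex (exo) face away from ring B, so both C7' epimers of 15 would converge on 17. The step needs oxidation of one ring only (secured by ether against ester and by potential control), attack at C8 and not C8' (secured by the larger share of positive charge at the more substituted carbon, against sterics) and a stop after two electrons (17 has lost the cyclopropane conjugation and should be harder to oxidise, the charge is limited, and the protons are reduced to H2 at the cathode). The closest known reaction type is the anodic or photoredox 1,3-dioxygenation and related 1,3-difunctionalisation of simple arylcyclopropanes through their radical cations, for which inversion and attack at the more substituted carbon are established; new here are the fused, fully substituted cyclopropane, the pairing of external water with an internal alcohol, and the second oxidisable ring.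

Step 11
Reactants: 17 the pivalate benzyl ether
Product: 18 (7R,7'S,8S,8'R)-8-hydroxysyringaresinol 4'-benzyl ether
Conditions: K2CO3 (2 equiv), degassed MeOH, argon, 40 °C; neutral aqueous work-up
Reagents that add atoms: none
Why: Base-promoted methanolysis (transesterification) of the aryl ester, run under argon and before the hydrogenolysis so that only one air-sensitive syringyl phenolate is exposed to base; no stereocentre is touched.

Step 12
Reactants: 18 the monobenzyl ether
Product: 19 8-hydroxysyringaresinol
Conditions: H2 (1 atm), 10% Pd/C, EtOAc–MeOH 1:1, rt, stopped as soon as 18 is consumed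
Reagents that add atoms: none
Why: Catalytic hydrogenolysis of an aryl benzyl ether; under neutral conditions at 1 atm the unhindered O–CH2Ph bond should be cleaved well before the hindered ring bonds C7–O2 and C7'–O1, as is usual in the last step of furofuran lignan syntheses.

Compound list
1 | syringaldehyde (4-hydroxy-3,5-dimethoxybenzaldehyde) | COc1cc(C=O)cc(OC)c1O | starting material
2 | 4-formyl-2,6-dimethoxyphenyl pivalate | COc1cc(C=O)cc(OC)c1OC(=O)C(C)(C)C | intermediate
3 | 2-bromoprop-2-en-1-ol | C=C(Br)CO | starting material
4 | [(2-bromoprop-2-en-1-yl)oxy](tert-butyl)diphenylsilane | C=C(Br)CO[Si](c1ccccc1)(c1ccccc1)C(C)(C)C | intermediate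
5 | 4-[(1R)-2-{[(tert-butyldiphenylsilyl)oxy]methyl}-1-hydroxyprop-2-en-1-yl]-2,6-dimethoxyphenyl pivalate | COc1cc([C@@H](O)C(=C)CO[Si](c2ccccc2)(c2ccccc2)C(C)(C)C)cc(OC)c1OC(=O)C(C)(C)C | intermediate
6 | allyl bromide | C=CCBr | starting material
7 | 4-[(1R)-1-(allyloxy)-2-{[(tert-butyldiphenylsilyl)oxy]methyl}prop-2-en-1-yl]-2,6-dimethoxyphenyl pivalate | COc1cc([C@@H](OCC=C)C(=C)CO[Si](c2ccccc2)(c2ccccc2)C(C)(C)C)cc(OC)c1OC(=O)C(C)(C)C | intermediate
8 | 4-[(2R)-3-{[(tert-butyldiphenylsilyl)oxy]methyl}-2,5-dihydrofuran-2-yl]-2,6-dimethoxyphenyl pivalate | COc1cc([C@H]2OCC=C2CO[Si](c3ccccc3)(c3ccccc3)C(C)(C)C)cc(OC)c1OC(=O)C(C)(C)C | intermediate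
9 | 4-[(2R)-3-(hydroxymethyl)-2,5-dihydrofuran-2-yl]-2,6-dimethoxyphenyl pivalate | COc1cc([C@H]2OCC=C2CO)cc(OC)c1OC(=O)C(C)(C)C | intermediate
10 | 4-(benzyloxy)-3,5-dimethoxybenzaldehyde | COc1cc(C=O)cc(OC)c1OCc1ccccc1 | intermediate
11 | p-toluenesulfonyl hydrazide | Cc1ccc(cc1)S(=O)(=O)NN | starting material
12 | (E)-N'-[4-(benzyloxy)-3,5-dimethoxybenzylidene]-4-methylbenzenesulfonohydrazide | COc1cc(/C=N/NS(=O)(=O)c2ccc(C)cc2)cc(OC)c1OCc1ccccc1 | intermediate
13 | 2-(benzyloxy)-5-(diazomethyl)-1,3-dimethoxybenzene (toluene solution only) | COc1cc(C=[N+]=[N-])cc(OC)c1OCc1ccccc1 | intermediate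
14 | [(4-benzyloxy-3,5-dimethoxyphenyl)(iodo)methyl]zinc iodide | COc1cc(C(I)[Zn]I)cc(OC)c1OCc1ccccc1 | intermediate
15 | 4-[(1S,2R,5R,6S)-6-(4-benzyloxy-3,5-dimethoxyphenyl)-1-(hydroxymethyl)-3-oxabicyclo[3.1.0]hexan-2-yl]-2,6-dimethoxyphenyl pivalate (C7 aryl anti to the cyclopropane; C7' aryl exo, cis to CH2OH) | COc1cc([C@H]2OC[C@@H]3[C@@H](c4cc(OC)c(OCc5ccccc5)c(OC)c4)[C@]23CO)cc(OC)c1OC(=O)C(C)(C)C | intermediate
16 | ring-opened C7' benzylic cation (ring B tetrahydrofuran; 8-OH and H8' on one face, CH2OH and C7' on the other) | COc1cc([CH+][C@H]2CO[C@H](c3cc(OC)c(OC(=O)C(C)(C)C)c(OC)c3)[C@@]2(O)CO)cc(OC)c1OCc1ccccc1 | intermediate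
17 | (7R,7'S,8S,8'R)-8-hydroxysyringaresinol 4-pivalate 4'-benzyl ether (cis-fused 3,7-dioxabicyclo[3.3.0]octane; 8-OH and H8' on the convex face; both aryl groups exo) | COc1cc([C@H]2OC[C@]3(O)[C@@H](c4cc(OC)c(OC(=O)C(C)(C)C)c(OC)c4)OC[C@H]23)cc(OC)c1OCc1ccccc1 | intermediate
18 | (7R,7'S,8S,8'R)-8-hydroxysyringaresinol 4'-benzyl ether | COc1cc([C@H]2OC[C@]3(O)[C@@H](c4cc(OC)c(O)c(OC)c4)OC[C@H]23)cc(OC)c1OCc1ccccc1 | intermediate
19 | (7R,7'S,8S,8'R)-8-hydroxysyringaresinol | COc1cc([C@H]2OC[C@]3(O)[C@@H](c4cc(OC)c(O)c(OC)c4)OC[C@H]23)cc(OC)c1O | target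

Total step count: 12.
Longest linear sequence: 9 steps from syringaldehyde (steps 1, 3, 4, 5, 6, 9, 10, 11, 12).

Steps most likely to fail

**Step 10 (new method).**
- What may go wrong:
  - Water may enter at the less hindered C8'.
  - Acetonitrile may compete as nucleophile.
  - The benzyl group may be lost from the radical cation.
  - Oxidation may continue at C7'–H of the product.
- The fallback uses known chemistry and opens the same C7'–C8 bond heterolytically. It sets out from 15 and comes back to the route at 18.
- Dess–Martin periodinane oxidises 15 to the donor–acceptor cyclopropanecarbaldehyde F1.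
- A Lewis-acid-catalysed Cloke–Wilson rearrangement (Sc(OTf)3, CH2Cl2, rt) breaks C7'–C8 and joins the aldehyde oxygen to C7'. This gives the bicyclic enol ether F2, in which ring A is closed and C8=C9 remains.
- Dimethyldioxirane (acetone–CH2Cl2, –78 to 0 °C) delivers oxygen to C8=C9 on the face of H8', the only face that leads to a cis-fused bicycle, and gives the enol ether epoxide F3.
- LiAlH4 (THF, –78 to 0 °C) opens the epoxide at the acetal carbon C9, as known for glycal epoxides, and cleaves the pivalate in the same operation.

**Step 9.**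
- What may go wrong:
  - Self-coupling of the diazo compound and of the short-lived aryl carbenoid may outrun transfer to the hindered trisubstituted alkene.
  - The hydroxyl group may be alkylated instead.
- The fallback builds the ring with a small, long-lived carbenoid and brings in the aryl group afterwards by cross-coupling. It sets out from 9 and comes back at 15.
- The zinc alkoxide of 9 (Et2Zn) is treated with the gem-dizinc carbenoid made from CHI3 and EtZnI (CH2Cl2, 0 °C).
- This alkoxide-directed zinciocyclopropanation, again anti to the C7 aryl group, gives the cyclopropylzinc iodide F4 with zinc cis to the CH2O group.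
- F4 is coupled in the same flask with 2-(benzyloxy)-5-bromo-1,3-dimethoxybenzene F5, made from commercial 4-bromo-2,6-dimethoxyphenol, BnBr and K2CO3. The coupling is a Negishi reaction (Pd(OAc)2, SPhos, THF, 50 °C) that proceeds with retention.

**Step 3.**
- What may go wrong: facial selectivity of the chiral chromium reagent toward an aromatic aldehyde may be poor, or activation of the alkenyl bromide in THF may be slow.
- The fallback replaces asymmetric induction by resolution. It sets out from 2 and 4 and comes back at 5.
- The ligand-free coupling (CrCl2, NiCl2 1 mol %, DMF, rt) gives the racemic allylic alcohol F6.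
- F6 is subjected to a Sharpless kinetic resolution (Ti(OiPr)4, L-(+)-diisopropyl tartrate, t-BuOOH 0.6 equiv, 4 Å sieves, CH2Cl2, –20 °C).
- The (S)-enantiomer should be consumed faster, as the epoxy alcohol F7. The slow-reacting (R)-enantiomer is recovered by chromatography.

Further compounds
F1 | step 10 | 4-[(1R,2R,5R,6S)-6-(4-benzyloxy-3,5-dimethoxyphenyl)-1-formyl-3-oxabicyclo[3.1.0]hexan-2-yl]-2,6-dimethoxyphenyl pivalate | COc1cc([C@H]2OC[C@@H]3[C@@H](c4cc(OC)c(OCc5ccccc5)c(OC)c4)[C@]23C=O)cc(OC)c1OC(=O)C(C)(C)C
F2 | step 10 | 8,9-didehydro furofuran (ring A enol ether C8=C9, both aryl groups on the face of H8') | COc1cc([C@H]2OC=C3[C@@H](c4cc(OC)c(OC(=O)C(C)(C)C)c(OC)c4)OC[C@H]23)cc(OC)c1OCc1ccccc1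
F3 | step 10 | 8,9-epoxide of F2 (oxygen on the face of H8') | COc1cc([C@H]2O[C@H]3O[C@]34[C@@H](c5cc(OC)c(OC(=O)C(C)(C)C)c(OC)c5)OC[C@H]24)cc(OC)c1OCc1ccccc1
F4 | step 9 | exo-6-(iodozincio)-1-(hydroxymethyl)-3-oxabicyclo[3.1.0]hexane derived from 9 (hydroxyl shown free; a zinc alkoxide in the flask) | COc1cc([C@H]2OC[C@@H]3[C@@H]([Zn]I)[C@]23CO)cc(OC)c1OC(=O)C(C)(C)C
F5 | step 9 | 2-(benzyloxy)-5-bromo-1,3-dimethoxybenzene | COc1cc(Br)cc(OC)c1OCc1ccccc1
F6 | step 3 | racemic 4-[2-{[(tert-butyldiphenylsilyl)oxy]methyl}-1-hydroxyprop-2-en-1-yl]-2,6-dimethoxyphenyl pivalate | COc1cc(C(O)C(=C)CO[Si](c2ccccc2)(c2ccccc2)C(C)(C)C)cc(OC)c1OC(=O)C(C)(C)C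
F7 | step 3 | epoxy alcohol from the (S)-enantiomer of F6 | COc1cc([C@H](O)[C@@]2(CO[Si](c3ccccc3)(c3ccccc3)C(C)(C)C)CO2)cc(OC)c1OC(=O)C(C)(C)C
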